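Remark on the chemistry: chain carbons are numbered C1 (ketone carbon) to C18 as in the target throughout. Ethynylmagnesium bromide 9 is taken as a purchased THF solution and bromide 8 as material of high Z purity.

## Analysis of the target

Target 27 is (6Z,9R,10E,12Z,15Z)-1-(2,6-dihydroxy-4-methoxyphenyl)-9-hydroxyoctadeca-6,10,12,15-tetraen-1-one. It is an unbranched C18 chain whose C1 is the carbonyl of an aryl ketone on a benzene ring with hydroxyls at both ortho positions and a methoxy group para. This benzene ring is the only ring, and it can be bought with its oxygenation in place as acetophenone 18, so no ring has to be built. The chain carries a 6Z olefin, a single stereocentre at C9 (R, secondary alcohol), a 10E,12Z diene attached directly to C9, a doubly allylic methylene at C14 and a 15Z olefin. With only one stereocentre, the task is absolute configuration plus four olefin geometries, not relative stereochemistry. The sensitive parts are three: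

- the C9 dienyl carbinol, which ionises to a pentadienyl cation under acid;
- the skipped C12–C16 diene, which autoxidises and can be drawn into conjugation by strong base;
- the E,Z geometry of the diene.

The difficulty is to place the C9 oxygen with R configuration beside a diene of defined geometry and then reach the aryl ketone without acid and without a late phenol deprotection. The strategy rests on one feature. A C9 carbinol next to C10=C11 (E) conjugated with C12=C13 (Z) is what a 9,10-epoxide gives when it opens with loss of a hydrogen from C11, the methylene between the oxirane and the 12Z olefin. That epoxide is the cis-(9R,10S) compound 13.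

## Retrosynthetic reasoning

**27 from 26.** The last operation only frees the C9 hydroxyl of silyl ether 26 with fluoride. The finished tetraene then never meets acid, and the phenols are already free.

**26 from 17 and 24 (C6=C7).** The isolated 6Z olefin is cut by a Wittig disconnection into aldehyde 17 (C7–C18) and phosphonium salt 24 (C1–C6 with the arene), which reacts as ylide 25. The cut is made here because it is the only olefin not in conjugation, so its geometry can be set independently by an unstabilised ylide. The ylide must sit on C6: an ylide on C7 would have the C9 oxygen in the β position and would expel it. Salt 24 carries free phenols on purpose. With base they become phenoxides, which turn the ketone into a vinylogous carboxylate that 25 neither attacks intramolecularly (a six-membered ring would otherwise be within reach) nor enolises. No acid-labile aryl ether then has to be removed from the polyene.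

**24 from 18 and 20 (C2–C3).** Salt 24 comes from iodide 23 by quaternisation. Iodide 23 comes from its bis(methoxymethyl) ether 22, and 22 from the enolate 21 of protected acetophenone 19 and diiodide 20. The arene, its substitution pattern and C1–C2 are bought in 18. The acetal groups serve only the enolate step and are removed before any acid-sensitive unit exists.

**17 from 14.** Aldehyde 17 arises by oxidation of primary alcohol 16, which comes from bis-silyl ether 15 by selective loss of the primary silyl group; 15 is the silylated dienol 14. Using the same silyl group on O7 and O9 makes the sequence indifferent to any silyl shift between the two oxygens.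

**14 from 13 (key disconnection).** The C10=C11 double bond and the free C9 hydroxyl are traced back to the 9,10-oxirane of 13. In the forward sense one C–H bond at C11 and the C10–O bond are broken and the diene is created in conjugation. This is chosen over an olefination route to the diene because the C9 configuration is then set earlier by a reagent-controlled epoxidation, and the E geometry follows from the elimination itself.

**13 from 7 and 10 (C11–C12).** The 12Z olefin of 13 is the semi-hydrogenation product of alkyne 12. The C11–C12 bond of 12 is made by displacing the primary triflate of 7 with acetylide 11, generated from enyne 10. Enyne 10, which brings C12–C18 with the 15Z olefin, is the coupling product of bromide 8 and Grignard reagent 9. The alkyne guarantees that C11 is a methylene flanked by the oxirane and the future olefin.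

**7 from 1.** Triflate 7 is the sulfonate of epoxy alcohol 6. Alcohol 6 comes from asymmetric epoxidation of Z-allylic alcohol 5, the step that fixes C9. Alcohol 5 is reached by semi-hydrogenation of propargylic alcohol 4, made by hydroxymethylation of acetylide 3 derived from silyl ether 2 of butynol 1.

## Alternatives that were turned down

**Alternative 1:** The benzene ring is disconnected at the bond between the acyl-bearing carbon and a hydroxylated carbon. In the forward sense the open-chain triketo ester A2 folds by intramolecular Claisen condensation (C6 carbanion onto the C1 ester) and enolises to acylphloroglucinol A1.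
- For: it mirrors the polyketide origin, needs no phenol protecting group, and makes the ring with all three oxygens in one step. On these points it is stronger than the chosen route.
- Against: A2 already contains the whole C2–C18 chain with the C9 silyl ether and all four olefins. The stereocentre and the diene must therefore be made first, and the valuable chain is then exposed to polyanion chemistry.
- Against: a 3,5,7-triketo ester can fold three ways (C6 onto C1, C2 onto C7 to a resorcylate, or O-acylation to a hydroxypyrone). The choice is governed by counter-ion and medium, not by the substrate.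
- Against: A1 is a triphenol and still needs selective methylation of the para hydroxyl and desilylation.
- Comparison: the advantage of building the ring has no value when the arene can be bought correctly substituted. The chosen strategy puts its risk into a C12 fragment early instead of a late cyclisation of the complete chain.

**Alternative 2:** The C9–O bond is disconnected on an intact fatty acid. A 9R-specific lipoxygenase removes a C11 hydrogen from stearidonic acid A4 and delivers dioxygen to C9 of the resulting pentadienyl radical, giving hydroperoxide A3 with the 10E,12Z diene.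
- For: one operation sets the C9 configuration and the E geometry and keeps three Z olefins from a purchasable C18 acid. For C2–C18 this is far shorter than the chosen route, and that is conceded.
- Against: A4 has three doubly allylic methylenes (C8, C11, C14), and each radical can be oxygenated at either terminus. Position and face therefore rest wholly on the fit of this ω-3 tetraenoate in the enzyme.
- Against: A3 is a hydroperoxide with a carboxylic acid at C1. After reduction and protection, the C1–aryl bond must be formed on the complete tetraene. Acylation of an electron-rich arene needs acid and offers two non-equivalent ring positions. Addition of a protected aryl-metal to an activated acid brings back a phenol deprotection.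
- Comparison: what is saved in the chain is paid back at C1. The chosen strategy has the ketone and the arene in place from the start and uses only ordinary reagents.

**Alternative 3:** The C1–C2 bond is disconnected. The carbanion of aryl dithiane A7, an acyl-anion equivalent, displaces iodide from A6, the complete C2–C18 chain, to give A5.
- For: it is convergent, avoids enolate alkylation with a dihalide, and keeps the ketone masked so that no keto-ylide question arises. In convergence it equals the chosen Wittig union.
- Against: the anion of A7 is a tertiary benzylic carbanion between two ortho alkoxy groups and is hindered for substitution.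
- Against: A6 must already hold the 6Z olefin and the dienol, so the chain synthesis is no shorter and an equivalent of the chosen key step is still required.
- Against: A5 must then lose a dithiane under soft-metal, halonium or oxidative conditions that also attack the conjugated and skipped olefins. It must also lose two aryl acetals under acid that ionises C9.
- Comparison: three risky unmasking events on the finished polyene stand against a single fluoride step in the chosen strategy.

Key step: step 9

## Route

Step 1
Reactants: 1 but-3-yn-1-ol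
Product: 2 tert-butyl(but-3-yn-1-yloxy)dimethylsilane
Conditions: TBSCl, imidazole, CH2Cl2, 0 °C to rt
Reagents that add atoms: tert-butyldimethylsilyl chloride, CC(C)(C)[Si](C)(C)Cl
Why: Imidazole-promoted silylation of a primary alcohol; the silyl ether should survive organolithium reagents, hydrogenation, the titanium epoxidation, triflation and the lithium amide of step 9.

Step 2
Reactants: 2 tert-butyl(but-3-yn-1-yloxy)dimethylsilane
Product: 4 5-(tert-butyldimethylsilyloxy)pent-2-yn-1-ol, via lithium acetylide 3 (not isolated)
Conditions: n-BuLi, THF, −78 °C; (CH2O)n, −78 °C to rt; aq. NH4Cl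
Reagents that add atoms: paraformaldehyde (as formaldehyde), C=O
Why: Deprotonation of the terminal alkyne and addition of the acetylide to formaldehyde (hydroxymethylation) should give the propargylic alcohol that supplies C11.

Step 3
Reactants: 4 5-(tert-butyldimethylsilyloxy)pent-2-yn-1-ol
Product: 5 (2Z)-5-(tert-butyldimethylsilyloxy)pent-2-en-1-ol
Conditions: H2 (1 atm), Pd/CaCO3 poisoned with Pb(OAc)2 (Lindlar catalyst), quinoline, EtOAc, rt
Reagents that add atoms: none
Why: Lindlar semi-hydrogenation delivers both hydrogens to one face of the alkyne and should give the Z-allylic alcohol; quinoline limits over-reduction.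

Step 4
Reactants: 5 (2Z)-5-(tert-butyldimethylsilyloxy)pent-2-en-1-ol
Product: 6 {(2S,3R)-3-[2-(tert-butyldimethylsilyloxy)ethyl]oxiran-2-yl}methanol
Conditions: Ti(OiPr)4 (0.2 equiv), diethyl L-(+)-tartrate (0.25 equiv), t-BuOOH, 4 Å molecular sieves, CH2Cl2, −20 °C
Reagents that add atoms: tert-butyl hydroperoxide, CC(C)(C)OO
Why: Sharpless asymmetric epoxidation; with the L-(+)-tartrate ligand the peroxide oxygen is delivered to the olefin face that makes the carbinol-bearing carbon (C10) S and C9 R, as is general for (Z)-2-alken-1-ols. The cis relationship comes from the olefin geometry, and the C9 configuration of the target is set here by the reagent.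

Step 5
Reactants: 6 {(2S,3R)-3-[2-(tert-butyldimethylsilyloxy)ethyl]oxiran-2-yl}methanol
Product: 7 {(2S,3R)-3-[2-(tert-butyldimethylsilyloxy)ethyl]oxiran-2-yl}methyl trifluoromethanesulfonate
Conditions: Tf2O, pyridine, CH2Cl2, −78 to −40 °C; cold aqueous work-up, used at once without chromatography
Reagents that add atoms: trifluoromethanesulfonic anhydride, O=S(=O)(OS(=O)(=O)C(F)(F)F)C(F)(F)F
Why: Sulfonylation of the primary alcohol at low temperature should give the epoxy triflate, which is reactive enough to be displaced below −30 °C, where the oxirane is not attacked.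

Step 6
Reactants: 8 (2Z)-1-bromopent-2-ene; 9 ethynylmagnesium bromide
Product: 10 (4Z)-hept-4-en-1-yne
Conditions: 9 (2.5 equiv), CuCl (5 mol %), THF, 0 °C to rt; distillation
Reagents that add atoms: none
Why: Copper-catalysed coupling of an alkynyl Grignard reagent with a primary allylic bromide should proceed at the halide-bearing carbon with retention of the Z olefin; the excess of 9 suppresses a second allylation of the product.

Step 7
Reactants: 10 (4Z)-hept-4-en-1-yne; 7 {(2S,3R)-3-[2-(tert-butyldimethylsilyloxy)ethyl]oxiran-2-yl}methyl trifluoromethanesulfonate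
Product: 12 tert-butyldimethyl{2-[(2R,3S)-3-[(5Z)-oct-5-en-2-yn-1-yl]oxiran-2-yl]ethoxy}silane, via lithium acetylide 11 (not isolated)
Conditions: 10, n-BuLi, THF, −78 °C; then 7, DMPU, −78 to −30 °C
Reagents that add atoms: none
Why: SN2 displacement of a primary triflate by a lithium acetylide forms C11–C12; without a Lewis acid the oxirane is not opened, so C9 and C10 are untouched.

Step 8
Reactants: 12 tert-butyldimethyl{2-[(2R,3S)-3-[(5Z)-oct-5-en-2-yn-1-yl]oxiran-2-yl]ethoxy}silane
Product: 13 tert-butyldimethyl{2-[(2R,3S)-3-[(2Z,5Z)-octa-2,5-dien-1-yl]oxiran-2-yl]ethoxy}silane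
Conditions: H2 (1 atm), Pd/CaCO3 poisoned with Pb(OAc)2, quinoline, hexane–EtOAc, rt
Reagents that add atoms: none
Why: Lindlar semi-hydrogenation of the internal alkyne should give the 12Z olefin; the existing Z olefin and the oxirane are inert under these conditions.

Step 9
Reactants: 13 tert-butyldimethyl{2-[(2R,3S)-3-[(2Z,5Z)-octa-2,5-dien-1-yl]oxiran-2-yl]ethoxy}silane
Product: 14 (3R,4E,6Z,9Z)-1-(tert-butyldimethylsilyloxy)dodeca-4,6,9-trien-3-ol
Conditions: LiNEt2 (3 equiv, from Et2NH and n-BuLi), Et2O–hexane, 0 °C to rt; aq. NH4Cl
Reagents that add atoms: none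
Why: The lithium amide binds the oxirane oxygen and, through a cyclic syn transition state, removes the C11 hydrogen that eclipses the C10–O bond, so that C10–O breaks as C10=C11 forms; no ring is closed. This is the lithium dialkylamide isomerisation of epoxides to allylic alcohols, and its closest precedent is the opening of a cis-epoxide one methylene away from a Z olefin to the conjugated E,Z-dienol. No stereocentre is created: no bond to C9 is broken, so the R configuration from step 4 is carried over, while the C10 stereocentre is consumed. Site selectivity between the two methylenes flanking the oxirane is needed; C11–H is allylic to the 12Z olefin and its loss gives a conjugated diene, whereas C8–H is unactivated because C7 is kept saturated as the silyloxyethyl arm. The 10E geometry follows from the transition state, in which the vinyl group on C11 turns away from the oxirane carbon C9 and its cis substituent; the 12Z olefin is not involved. The doubly allylic C14 methylene is out of reach of the oxygen-bound amide, and free amide in ether at or below room temperature should remove its hydrogen only slowly, so base excess and reaction time are kept small. A shift of the silyl group from O7 to O9 in the lithium alkoxide would be harmless, because step 10 puts the same group on whichever oxygen is free.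

Step 10
Reactants: 14 (3R,4E,6Z,9Z)-1-(tert-butyldimethylsilyloxy)dodeca-4,6,9-trien-3-ol
Product: 15 (3R,4E,6Z,9Z)-1,3-bis(tert-butyldimethylsilyloxy)dodeca-4,6,9-triene
Conditions: TBSCl, imidazole, DMF, rt
Reagents that add atoms: tert-butyldimethylsilyl chloride, CC(C)(C)[Si](C)(C)Cl
Why: Silylation of the secondary allylic alcohol under base protects C9–O against elimination in the aldehyde and ylide steps without ionising the dienyl carbinol.

Step 11
Reactants: 15 (3R,4E,6Z,9Z)-1,3-bis(tert-butyldimethylsilyloxy)dodeca-4,6,9-triene
Product: 16 (3R,4E,6Z,9Z)-3-(tert-butyldimethylsilyloxy)dodeca-4,6,9-trien-1-ol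
Conditions: HF·pyridine, excess pyridine, THF, 0 °C
Reagents that add atoms: none
Why: Buffered HF·pyridine should cleave the unhindered primary silyl ether well before the secondary one (steric differentiation); the pyridine buffer keeps the medium too weakly acidic to ionise the C9 dienyl position.

Step 12
Reactants: 16 (3R,4E,6Z,9Z)-3-(tert-butyldimethylsilyloxy)dodeca-4,6,9-trien-1-ol
Product: 17 (3R,4E,6Z,9Z)-3-(tert-butyldimethylsilyloxy)dodeca-4,6,9-trienal
Conditions: Dess–Martin periodinane, NaHCO3, CH2Cl2, 0 °C to rt; used at once
Reagents that add atoms: none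
Why: Dess–Martin oxidation under bicarbonate buffer is neutral and should leave the polyene and the β-silyloxy group intact; the aldehyde is not stored because it can lose the silyloxy group by β-elimination.

Step 13
Reactants: 18 1-(2,6-dihydroxy-4-methoxyphenyl)ethan-1-one
Product: 19 1-[4-methoxy-2,6-bis(methoxymethoxy)phenyl]ethan-1-one
Conditions: NaH (2.5 equiv), MOMCl (2.5 equiv), DMF, 0 °C to rt
Reagents that add atoms: chloromethyl methyl ether, COCCl
Why: Williamson-type O-alkylation; full deprotonation with NaH is used because both phenols are hydrogen-bonded to the ketone and react sluggishly with amine bases.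

Step 14
Reactants: 19 1-[4-methoxy-2,6-bis(methoxymethoxy)phenyl]ethan-1-one; 20 1,4-diiodobutane
Product: 22 6-iodo-1-[4-methoxy-2,6-bis(methoxymethoxy)phenyl]hexan-1-one, via lithium enolate 21 (not isolated)
Conditions: LiN(iPr)2 (1.0 equiv), THF, −78 °C; then 20 (4 equiv), DMPU, −78 to −20 °C
Reagents that add atoms: none
Why: Alkylation of a kinetically formed lithium enolate with a primary iodide forms C2–C3; the large excess of diiodide favours mono-substitution of the electrophile.

Step 15
Reactants: 22 6-iodo-1-[4-methoxy-2,6-bis(methoxymethoxy)phenyl]hexan-1-one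
Product: 23 1-(2,6-dihydroxy-4-methoxyphenyl)-6-iodohexan-1-one
Conditions: TsOH·H2O (cat.), MeOH, 40 °C
Reagents that add atoms: none
Why: Acid-catalysed acetal exchange with methanol removes both aryl acetals; it is done at this stage, where nothing acid-sensitive is present, and a non-halide acid avoids halogen exchange at C6.

Step 16
Reactants: 23 1-(2,6-dihydroxy-4-methoxyphenyl)-6-iodohexan-1-one
Product: 24 [6-(2,6-dihydroxy-4-methoxyphenyl)-6-oxohexyl]triphenylphosphonium iodide
Conditions: PPh3, MeCN, reflux
Reagents that add atoms: triphenylphosphine, c1ccccc1P(c1ccccc1)c1ccccc1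
Why: SN2 quaternisation of triphenylphosphine by a primary iodide; the phenols are not alkylated in the absence of base.

Step 17
Reactants: 24 [6-(2,6-dihydroxy-4-methoxyphenyl)-6-oxohexyl]triphenylphosphonium iodide; 17 (3R,4E,6Z,9Z)-3-(tert-butyldimethylsilyloxy)dodeca-4,6,9-trienal
Product: 26 (6Z,9R,10E,12Z,15Z)-9-(tert-butyldimethylsilyloxy)-1-(2,6-dihydroxy-4-methoxyphenyl)octadeca-6,10,12,15-tetraen-1-one, via disodium bis-phenoxide ylide 25 (not isolated)
Conditions: 24 (1.6 equiv), NaN(SiMe3)2 (2.95 equiv per 24), THF–HMPA, −78 to 0 °C; then 17, −78 to −20 °C; aq. NH4Cl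
Reagents that add atoms: none
Why: Wittig olefination with an unstabilised ylide under lithium-free conditions should give the 6Z olefin by kinetic formation of the cis-oxaphosphetane. The first two equivalents of base turn the phenols into phenoxides, which make the ketone a vinylogous carboxylate inert to the ylide and to enolisation, as in Wittig reactions of carboxylate-bearing ylides. A slight deficit of base leaves none to enolise the aldehyde, so C9 is not touched.

Step 18
Reactants: 26 (6Z,9R,10E,12Z,15Z)-9-(tert-butyldimethylsilyloxy)-1-(2,6-dihydroxy-4-methoxyphenyl)octadeca-6,10,12,15-tetraen-1-one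
Product: 27 (6Z,9R,10E,12Z,15Z)-1-(2,6-dihydroxy-4-methoxyphenyl)-9-hydroxyoctadeca-6,10,12,15-tetraen-1-one
Conditions: Bu4NF, AcOH, THF, 0 °C to rt, under argon
Reagents that add atoms: none
Why: Fluoride-mediated desilylation buffered with acetic acid frees the C9 hydroxyl without acid ionisation of the dienyl carbinol or base-mediated isomerisation of the skipped diene; the C–O bond at C9 is not broken, so the configuration is kept.

## Compound list

1 | but-3-yn-1-ol | C#CCCO | starting material
2 | tert-butyl(but-3-yn-1-yloxy)dimethylsilane | C#CCCO[Si](C)(C)C(C)(C)C | intermediate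
3 | [4-(tert-butyldimethylsilyloxy)but-1-yn-1-yl]lithium | [Li]C#CCCO[Si](C)(C)C(C)(C)C | intermediate
4 | 5-(tert-butyldimethylsilyloxy)pent-2-yn-1-ol | OCC#CCCO[Si](C)(C)C(C)(C)C | intermediate
5 | (2Z)-5-(tert-butyldimethylsilyloxy)pent-2-en-1-ol | OC/C=C\CCO[Si](C)(C)C(C)(C)C | intermediate
6 | {(2S,3R)-3-[2-(tert-butyldimethylsilyloxy)ethyl]oxiran-2-yl}methanol | OC[C@@H]1O[C@@H]1CCO[Si](C)(C)C(C)(C)C | intermediate
7 | {(2S,3R)-3-[2-(tert-butyldimethylsilyloxy)ethyl]oxiran-2-yl}methyl trifluoromethanesulfonate | FC(F)(F)S(=O)(=O)OC[C@@H]1O[C@@H]1CCO[Si](C)(C)C(C)(C)C | intermediate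
8 | (2Z)-1-bromopent-2-ene | CC/C=C\CBr | starting material
9 | ethynylmagnesium bromide | C#C[Mg]Br | starting material
10 | (4Z)-hept-4-en-1-yne | CC/C=C\CC#C | intermediate
11 | [(4Z)-hept-4-en-1-yn-1-yl]lithium | CC/C=C\CC#C[Li] | intermediate
12 | tert-butyldimethyl{2-[(2R,3S)-3-[(5Z)-oct-5-en-2-yn-1-yl]oxiran-2-yl]ethoxy}silane | CC/C=C\CC#CC[C@@H]1O[C@@H]1CCO[Si](C)(C)C(C)(C)C | intermediate
13 | tert-butyldimethyl{2-[(2R,3S)-3-[(2Z,5Z)-octa-2,5-dien-1-yl]oxiran-2-yl]ethoxy}silane | CC/C=C\C/C=C\C[C@@H]1O[C@@H]1CCO[Si](C)(C)C(C)(C)C | intermediate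
14 | (3R,4E,6Z,9Z)-1-(tert-butyldimethylsilyloxy)dodeca-4,6,9-trien-3-ol | CC/C=C\C/C=C\C=C\[C@H](O)CCO[Si](C)(C)C(C)(C)C | intermediate
15 | (3R,4E,6Z,9Z)-1,3-bis(tert-butyldimethylsilyloxy)dodeca-4,6,9-triene | CC/C=C\C/C=C\C=C\[C@H](O[Si](C)(C)C(C)(C)C)CCO[Si](C)(C)C(C)(C)C | intermediate
16 | (3R,4E,6Z,9Z)-3-(tert-butyldimethylsilyloxy)dodeca-4,6,9-trien-1-ol | CC/C=C\C/C=C\C=C\[C@H](O[Si](C)(C)C(C)(C)C)CCO | intermediate
17 | (3R,4E,6Z,9Z)-3-(tert-butyldimethylsilyloxy)dodeca-4,6,9-trienal | CC/C=C\C/C=C\C=C\[C@H](O[Si](C)(C)C(C)(C)C)CC=O | intermediate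
18 | 1-(2,6-dihydroxy-4-methoxyphenyl)ethan-1-one | CC(=O)c1c(O)cc(OC)cc1O | starting material
19 | 1-[4-methoxy-2,6-bis(methoxymethoxy)phenyl]ethan-1-one | CC(=O)c1c(OCOC)cc(OC)cc1OCOC | intermediate
20 | 1,4-diiodobutane | ICCCCI | starting material
21 | lithium 1-[4-methoxy-2,6-bis(methoxymethoxy)phenyl]ethen-1-olate | C=C(O[Li])c1c(OCOC)cc(OC)cc1OCOC | intermediate
22 | 6-iodo-1-[4-methoxy-2,6-bis(methoxymethoxy)phenyl]hexan-1-one | ICCCCCC(=O)c1c(OCOC)cc(OC)cc1OCOC | intermediate
23 | 1-(2,6-dihydroxy-4-methoxyphenyl)-6-iodohexan-1-one | ICCCCCC(=O)c1c(O)cc(OC)cc1O | intermediate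
24 | [6-(2,6-dihydroxy-4-methoxyphenyl)-6-oxohexyl]triphenylphosphonium iodide | [I-].O=C(CCCCC[P+](c1ccccc1)(c1ccccc1)c1ccccc1)c1c(O)cc(OC)cc1O | intermediate
25 | disodium 5-methoxy-2-[6-(triphenylphosphoranylidene)hexanoyl]benzene-1,3-bis(olate) | [Na+].[Na+].[O-]c1cc(OC)cc([O-])c1C(=O)CCCCC=P(c1ccccc1)(c1ccccc1)c1ccccc1 | intermediate
26 | (6Z,9R,10E,12Z,15Z)-9-(tert-butyldimethylsilyloxy)-1-(2,6-dihydroxy-4-methoxyphenyl)octadeca-6,10,12,15-tetraen-1-one | CC/C=C\C/C=C\C=C\[C@H](O[Si](C)(C)C(C)(C)C)C/C=C\CCCCC(=O)c1c(O)cc(OC)cc1O | intermediate
27 | (6Z,9R,10E,12Z,15Z)-1-(2,6-dihydroxy-4-methoxyphenyl)-9-hydroxyoctadeca-6,10,12,15-tetraen-1-one | CC/C=C\C/C=C\C=C\[C@H](O)C/C=C\CCCCC(=O)c1c(O)cc(OC)cc1O | target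

## Step count and least certain steps

Total: 18 steps. Longest linear sequence: 13 steps (steps 1–5, 7–12, 17 and 18). Step 6 and steps 13–16 are side branches.

**Step 9 (key step).** The most likely failure is removal of a hydrogen from the doubly allylic C14 methylene, in 13 or more readily in the alkoxide of 14 where C14 lies between a diene and an olefin. The skipped olefin would then migrate into conjugation. A second failure is sluggish β-elimination with competing metalation of the oxirane carbon. The fallback builds the dienol without any strong base acting on the skipped diene. It sets out from epoxy alcohol 6 and returns at 14.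
- Appel chlorination of 6 (PPh3, CCl4) should give tert-butyl{2-[(2R,3R)-3-(chloromethyl)oxiran-2-yl]ethoxy}dimethylsilane F1.
- Double elimination of F1 with LiN(iPr)2 (3 equiv, THF, −78 to −30 °C) opens the oxirane and expels chloride. It should give (3R)-5-(tert-butyldimethylsilyloxy)pent-1-yn-3-ol F2, with C9 untouched.
- Hydrozirconation with Cp2Zr(H)Cl (excess, the first equivalent being consumed by the hydroxyl) and iodinolysis with I2 should give (1E,3R)-5-(tert-butyldimethylsilyloxy)-1-iodopent-1-en-3-ol F3.
- Sonogashira coupling of F3 with enyne 10 (PdCl2(PPh3)2, CuI, Et2NH) should give (3R,4E,9Z)-1-(tert-butyldimethylsilyloxy)dodeca-4,9-dien-6-yn-3-ol F4.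
- Semi-reduction of the conjugated triple bond with zinc activated by Cu(OAc)2 and AgNO3 in aqueous methanol should give 14.

**Step 4.** Facial discrimination is less complete and turnover slower for Z-allylic alcohols than for E ones, which would erode the enantiomeric purity of C9 and hence of 27. Since C10 is destroyed in step 9, only C9 matters, and it can be set on the E olefin. The fallback sets out from 4 and returns at 14.
- Reduction of 4 with NaAlH2(OCH2CH2OMe)2 should give (2E)-5-(tert-butyldimethylsilyloxy)pent-2-en-1-ol F5.
- Sharpless epoxidation with diethyl D-(−)-tartrate should give {(2R,3R)-3-[2-(tert-butyldimethylsilyloxy)ethyl]oxiran-2-yl}methanol F6.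
- Triflation as in step 5 should give {(2R,3R)-3-[2-(tert-butyldimethylsilyloxy)ethyl]oxiran-2-yl}methyl trifluoromethanesulfonate F7.
- Coupling with acetylide 11 as in step 7 should give tert-butyldimethyl{2-[(2R,3R)-3-[(5Z)-oct-5-en-2-yn-1-yl]oxiran-2-yl]ethoxy}silane F8.
- Lindlar reduction should give tert-butyldimethyl{2-[(2R,3R)-3-[(2Z,5Z)-octa-2,5-dien-1-yl]oxiran-2-yl]ethoxy}silane F9.
- The conditions of step 9 applied to this trans-(9R,10R)-epoxide should give 14 by the same syn elimination.

**Step 7.** Proton transfer from the allylic and propargylic C14 methylene of the enyne to acetylide 11 may lead to allenic or conjugated isomers, and triflate 7 may decompose while the coupling is slow. The fallback forms C13–C14 last with a mild copper-mediated coupling. It sets out from 7 and returns at 12.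
- Displacement of 7 with LiC≡CSiMe3 (THF–DMPU, −78 °C) should give tert-butyldimethyl{2-[(2R,3S)-3-[3-(trimethylsilyl)prop-2-yn-1-yl]oxiran-2-yl]ethoxy}silane F10.
- K2CO3 in methanol should give tert-butyldimethyl{2-[(2R,3S)-3-(prop-2-yn-1-yl)oxiran-2-yl]ethoxy}silane F11.
- Coupling of F11 with bromide 8 (CuI, NaI, K2CO3, DMF, rt) should give 12.

**Step 14.** Unreacted enolate 21 may deprotonate product 22, which then closes a five-membered ring onto its own iodide. One diiodide may also bridge two enolates. The fallback uses an electrophile with a single leaving group. It sets out from 19 and returns at 23.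
- Enolate 21 is alkylated with purchased 2-(4-bromobutoxy)oxane (NaI, DMPU) to give 1-[4-methoxy-2,6-bis(methoxymethoxy)phenyl]-6-(oxan-2-yloxy)hexan-1-one F12.
- TsOH in methanol removes all three acetals to give 1-(2,6-dihydroxy-4-methoxyphenyl)-6-hydroxyhexan-1-one F13.
- I2, PPh3 and imidazole convert only the aliphatic hydroxyl into the iodide, giving 23.

**Step 17.** The dianionic ylide 25 may be poorly soluble and slow to react. Loss of the β-silyloxy group from 17 by base-induced elimination towards the fully conjugated aldehyde may compete if any base is in excess. The fallback masks the phenols as silyl ethers that fall off in the final fluoride step. It sets out from 23 and returns at 27.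
- TBSOTf and 2,6-lutidine (CH2Cl2, −40 to 0 °C) should give 1-[2,6-bis(tert-butyldimethylsilyloxy)-4-methoxyphenyl]-6-iodohexan-1-one F14.
- PPh3 in MeCN should give {6-[2,6-bis(tert-butyldimethylsilyloxy)-4-methoxyphenyl]-6-oxohexyl}triphenylphosphonium iodide F15.
- Ylide formation with one equivalent of NaN(SiMe3)2 at −78 °C and immediate addition of 17 should give (6Z,9R,10E,12Z,15Z)-1-[2,6-bis(tert-butyldimethylsilyloxy)-4-methoxyphenyl]-9-(tert-butyldimethylsilyloxy)octadeca-6,10,12,15-tetraen-1-one F16. The ketone is shielded by the two ortho silyloxy groups.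
- Bu4NF with AcOH removes all three silyl groups to give 27.

## Further compounds

F1 | step 9 | tert-butyl{2-[(2R,3R)-3-(chloromethyl)oxiran-2-yl]ethoxy}dimethylsilane | ClC[C@@H]1O[C@@H]1CCO[Si](C)(C)C(C)(C)C
F2 | step 9 | (3R)-5-(tert-butyldimethylsilyloxy)pent-1-yn-3-ol | C#C[C@H](O)CCO[Si](C)(C)C(C)(C)C
F3 | step 9 | (1E,3R)-5-(tert-butyldimethylsilyloxy)-1-iodopent-1-en-3-ol | I/C=C/[C@H](O)CCO[Si](C)(C)C(C)(C)C
F4 | step 9 | (3R,4E,9Z)-1-(tert-butyldimethylsilyloxy)dodeca-4,9-dien-6-yn-3-ol | CC/C=C\CC#C/C=C/[C@H](O)CCO[Si](C)(C)C(C)(C)C
F5 | step 4 | (2E)-5-(tert-butyldimethylsilyloxy)pent-2-en-1-ol | OC/C=C/CCO[Si](C)(C)C(C)(C)C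
F6 | step 4 | {(2R,3R)-3-[2-(tert-butyldimethylsilyloxy)ethyl]oxiran-2-yl}methanol | OC[C@H]1O[C@@H]1CCO[Si](C)(C)C(C)(C)C
F7 | step 4 | {(2R,3R)-3-[2-(tert-butyldimethylsilyloxy)ethyl]oxiran-2-yl}methyl trifluoromethanesulfonate | FC(F)(F)S(=O)(=O)OC[C@H]1O[C@@H]1CCO[Si](C)(C)C(C)(C)C
F8 | step 4 | tert-butyldimethyl{2-[(2R,3R)-3-[(5Z)-oct-5-en-2-yn-1-yl]oxiran-2-yl]ethoxy}silane | CC/C=C\CC#CC[C@H]1O[C@@H]1CCO[Si](C)(C)C(C)(C)C
F9 | step 4 | tert-butyldimethyl{2-[(2R,3R)-3-[(2Z,5Z)-octa-2,5-dien-1-yl]oxiran-2-yl]ethoxy}silane | CC/C=C\C/C=C\C[C@H]1O[C@@H]1CCO[Si](C)(C)C(C)(C)C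
F10 | step 7 | tert-butyldimethyl{2-[(2R,3S)-3-[3-(trimethylsilyl)prop-2-yn-1-yl]oxiran-2-yl]ethoxy}silane | C[Si](C)(C)C#CC[C@@H]1O[C@@H]1CCO[Si](C)(C)C(C)(C)C
F11 | step 7 | tert-butyldimethyl{2-[(2R,3S)-3-(prop-2-yn-1-yl)oxiran-2-yl]ethoxy}silane | C#CC[C@@H]1O[C@@H]1CCO[Si](C)(C)C(C)(C)C
F12 | step 14 | 1-[4-methoxy-2,6-bis(methoxymethoxy)phenyl]-6-(oxan-2-yloxy)hexan-1-one | COCOc1cc(OC)cc(OCOC)c1C(=O)CCCCCOC1CCCCO1
F13 | step 14 | 1-(2,6-dihydroxy-4-methoxyphenyl)-6-hydroxyhexan-1-one | OCCCCCC(=O)c1c(O)cc(OC)cc1O
F14 | step 17 | 1-[2,6-bis(tert-butyldimethylsilyloxy)-4-methoxyphenyl]-6-iodohexan-1-one | ICCCCCC(=O)c1c(O[Si](C)(C)C(C)(C)C)cc(OC)cc1O[Si](C)(C)C(C)(C)C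
F15 | step 17 | {6-[2,6-bis(tert-butyldimethylsilyloxy)-4-methoxyphenyl]-6-oxohexyl}triphenylphosphonium iodide | [I-].O=C(CCCCC[P+](c1ccccc1)(c1ccccc1)c1ccccc1)c1c(O[Si](C)(C)C(C)(C)C)cc(OC)cc1O[Si](C)(C)C(C)(C)C
F16 | step 17 | (6Z,9R,10E,12Z,15Z)-1-[2,6-bis(tert-butyldimethylsilyloxy)-4-methoxyphenyl]-9-(tert-butyldimethylsilyloxy)octadeca-6,10,12,15-tetraen-1-one | CC/C=C\C/C=C\C=C\[C@H](O[Si](C)(C)C(C)(C)C)C/C=C\CCCCC(=O)c1c(O[Si](C)(C)C(C)(C)C)cc(OC)cc1O[Si](C)(C)C(C)(C)C
A1 | alternative 1 | (6Z,9R,10E,12Z,15Z)-9-(tert-butyldimethylsilyloxy)-1-(2,4,6-trihydroxyphenyl)octadeca-6,10,12,15-tetraen-1-one | CC/C=C\C/C=C\C=C\[C@H](O[Si](C)(C)C(C)(C)C)C/C=C\CCCCC(=O)c1c(O)cc(O)cc1O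
A2 | alternative 1 | methyl (12Z,15R,16E,18Z,21Z)-15-(tert-butyldimethylsilyloxy)-3,5,7-trioxotetracosa-12,16,18,21-tetraenoate | CC/C=C\C/C=C\C=C\[C@H](O[Si](C)(C)C(C)(C)C)C/C=C\CCCCC(=O)CC(=O)CC(=O)CC(=O)OC
A3 | alternative 2 | (6Z,9R,10E,12Z,15Z)-9-hydroperoxyoctadeca-6,10,12,15-tetraenoic acid | CC/C=C\C/C=C\C=C\[C@H](OO)C/C=C\CCCCC(=O)O
A4 | alternative 2 | stearidonic acid, (6Z,9Z,12Z,15Z)-octadeca-6,9,12,15-tetraenoic acid | CC/C=C\C/C=C\C/C=C\C/C=C\CCCCC(=O)O
A5 | alternative 3 | 2-[(5Z,8R,9E,11Z,14Z)-8-(tert-butyldimethylsilyloxy)heptadeca-5,9,11,14-tetraen-1-yl]-2-[4-methoxy-2,6-bis(methoxymethoxy)phenyl]-1,3-dithiane | CC/C=C\C/C=C\C=C\[C@H](O[Si](C)(C)C(C)(C)C)C/C=C\CCCCC1(SCCCS1)c1c(OCOC)cc(OC)cc1OCOC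
A6 | alternative 3 | (5Z,8R,9E,11Z,14Z)-8-(tert-butyldimethylsilyloxy)-1-iodoheptadeca-5,9,11,14-tetraene | CC/C=C\C/C=C\C=C\[C@H](O[Si](C)(C)C(C)(C)C)C/C=C\CCCCI
A7 | alternative 3 | 2-[4-methoxy-2,6-bis(methoxymethoxy)phenyl]-1,3-dithiane | COCOc1cc(OC)cc(OCOC)c1C1SCCCS1
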